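**Plan** (prostanoid numbering: C1 ester carbon, ring C8–C12, C20 chain end)

- Cuts: the C12 acetate goes back to a silyl ether. C7=C8 is cut by aldol condensation into a 2-chlorocyclopentenone and the C1–C7 (Z)-enal. C10–Cl is traced to the 10,11-epoxide and C14=C15 to a Wittig reaction of a ring aldehyde. The ring is opened at C9–C10 (alkyne hydroacylation) to an achiral dialdehyde, which comes from a propiolate ester and two allyl groups (bonds C8–C12 and C12–C13).
- Enabling feature: apart from its oxygen and the vinylic C11, the sole stereocentre C12 is bonded to two carbons that can both be CH2 groups, namely C13 and ring carbon C8 as long as C7=C8 is absent. The cyclopentenone C8–C9–C10–C11–C12 can therefore be closed on a 3-ethynyl-3-silyloxypentanedial in which C12 is prochiral and the two CH2CHO arms are enantiotopic.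
- Forward order: the cyclopentenone (the only ring) is closed first by the desymmetrising rhodium step. The lower chain is then joined at C14=C15, chlorine is placed on C10, the upper chain is joined at C7=C8, and the silyl ether is exchanged for the acetate.
- Stereochemistry: 12R comes from the chiral bisphosphine on rhodium, which chooses the formyl arm that becomes C8/C9. 14Z comes from the lithium-free Wittig reaction, 5Z from Lindlar reduction, and 7E from elimination to the more stable alkylidene.

Key step: step 5

Assumption: the sense of induction of Tol-BINAP for this new substrate class cannot be predicted with confidence; the route is written with the (R)-ligand, and the (S)-ligand is used instead if a test cyclisation selects the other arm (nothing else changes).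

Step 1
Reactants: 1 ethyl 3-(trimethylsilyl)propiolate; 2 allylmagnesium bromide (two equivalents are consumed)
Product: 4 4-[(trimethylsilyl)ethynyl]hepta-1,6-dien-4-ol, via allyl ynone 3 (not isolated)
Conditions: allylmagnesium bromide (2.5 equiv), Et2O, −78 °C → 0 °C; then H2O/aq. NH4Cl
Reagents that add atoms: allylmagnesium bromide (the second equivalent, which supplies the second allyl arm), C=CC[Mg]Br
Why: Twofold Grignard addition to an ester, in which the first equivalent displaces ethoxide to give the more electrophilic alkynyl ketone 3 and the second equivalent adds 1,2 to it (allylmagnesium reagents attack the carbonyl, not the silyl-capped alkyne terminus), so the symmetric tertiary carbinol with two identical allyl arms results.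

Step 2
Reactants: 4 4-[(trimethylsilyl)ethynyl]hepta-1,6-dien-4-ol
Product: 5 4-ethynylhepta-1,6-dien-4-ol
Conditions: K2CO3 (0.2 equiv), MeOH, rt
Reagents that add atoms: none
Why: Base-catalysed methanolysis of the alkynyl C–Si bond (protodesilylation) is routine and leaves the tertiary alcohol and both alkenes untouched.

Step 3
Reactants: 5 4-ethynylhepta-1,6-dien-4-ol
Product: 6 triethyl[(4-ethynylhepta-1,6-dien-4-yl)oxy]silane
Conditions: Et3SiOTf, 2,6-lutidine, CH2Cl2, −78 °C → 0 °C
Reagents that add atoms: triethylsilyl trifluoromethanesulfonate, CC[Si](CC)(CC)OS(=O)(=O)C(F)(F)F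
Why: Silyl triflate/lutidine silylation is the standard way to cap a hindered tertiary carbinol, and the terminal alkyne C–H is not silylated by this weak base.

Step 4
Reactants: 6 triethyl[(4-ethynylhepta-1,6-dien-4-yl)oxy]silane
Product: 8 3-ethynyl-3-(triethylsilyloxy)pentanedial, via bis-ozonide 7 (not isolated)
Conditions: O3 (one equivalent per alkene), CH2Cl2, −78 °C, Sudan Red 7B as end-point indicator; then PPh3, −78 °C → rt
Reagents that add atoms: ozone (two equivalents, one per alkene), [O-][O+]=O
Why: Ozonolysis with reductive work-up, in which ozone consumes the two monosubstituted alkenes far faster than the terminal alkyne and the dye marks the end point; the achiral dialdehyde is filtered through a short silica pad and used at once.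

Step 5
Reactants: 8 3-ethynyl-3-(triethylsilyloxy)pentanedial
Product: 9 (S)-4-(2-oxoethyl)-4-(triethylsilyloxy)cyclopent-2-en-1-one
Conditions: [Rh((R)-Tol-BINAP)]BF4 (10 mol %, from [Rh(nbd)((R)-Tol-BINAP)]BF4 and H2), degassed CH2Cl2 (0.05 M), rt
Reagents that add atoms: none
Why: Proposed new method: oxidative addition of a formyl C–H bond of 8 to the cationic monovalent rhodium bisphosphine complex should give an acyl hydride of trivalent rhodium with the alkyne bound to the same metal; the hydride then passes to the inner alkyne carbon C11 in a net trans addition, and the six-membered acyl(alkenyl)rhodacycle collapses by C9–C10 reductive elimination with release of monovalent rhodium. The closest known reaction type is the rhodium bisphosphine-catalysed trans-hydroacylation of 4-alkynals to cyclopent-2-enones, including its Tol-BINAP desymmetrisation of 3-alkoxy-4-alkynals that carry two enantiotopic alkynes; new here are the choice between two enantiotopic formyl arms, the terminal alkyne and the silyl ether on C12. The cyclopentenone C8–C9–C10–C11–C12 closes in a formal 5-endo-dig addition of the acyl carbon to the alkyne. C12, the only new stereocentre, is set by catalyst control: C–H insertion is reversible, so the chiral pocket of the bisphosphine decides at the ring-forming stage which arm becomes C8/C9 and which stays as the C13–C14 aldehyde, reading the bulky silyloxy group against the spectator arm. The step needs enantiotopic-group selectivity and chemoselectivity over decarbonylation; with a single alkyne both arms lead to the same constitution, and the fully substituted, oxygen-bearing C12 presses formyl group and alkyne together as in the known substrates. Once the alkyne is consumed the remaining aldehyde could only react further by a strained bridged hydroacylation of the ring alkene, so it should survive for the next step.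

Step 6
Reactants: 9 (S)-4-(2-oxoethyl)-4-(triethylsilyloxy)cyclopent-2-en-1-one; 10 hexyltriphenylphosphonium bromide
Product: 12 (S)-4-[(Z)-oct-2-en-1-yl]-4-(triethylsilyloxy)cyclopent-2-en-1-one, via phosphorus ylide 11 (not isolated)
Conditions: 10, NaN(SiMe3)2, THF, 0 °C; ylide solution (1.05 equiv) added to 9, THF, −78 °C → −20 °C
Reagents that add atoms: none
Why: Wittig olefination with a non-stabilised ylide under lithium-free conditions gives the Z alkene through the kinetically favoured cis-oxaphosphetane, and at −78 °C the ylide adds to the aldehyde much faster than it attacks the less electrophilic enone carbonyl or removes a proton.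

Step 7
Reactants: 12 (S)-4-[(Z)-oct-2-en-1-yl]-4-(triethylsilyloxy)cyclopent-2-en-1-one
Product: 13 (4S)-4-[(Z)-oct-2-en-1-yl]-4-(triethylsilyloxy)-6-oxabicyclo[3.1.0]hexan-2-one (both epoxide faces)
Conditions: 30% aq. H2O2, NaOH (0.3 equiv), MeOH, −20 °C → 0 °C
Reagents that add atoms: hydrogen peroxide, OO
Why: Weitz–Scheffer nucleophilic epoxidation, in which hydroperoxide adds to C11 of the enone and the enolate closes the oxirane while the electron-rich Z alkene is left alone; either epoxide face serves, since C10 and C11 become sp2 again in step 8.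

Step 8
Reactants: 13 (4S)-4-[(Z)-oct-2-en-1-yl]-4-(triethylsilyloxy)-6-oxabicyclo[3.1.0]hexan-2-one
Product: 15 (S)-2-chloro-4-[(Z)-oct-2-en-1-yl]-4-(triethylsilyloxy)cyclopent-2-en-1-one, via chlorohydrin 14 (not isolated)
Conditions: conc. aq. HCl (3 equiv), acetone, 0 °C → rt
Reagents that add atoms: hydrogen chloride, Cl
Why: Acid-mediated opening of an α,β-epoxy ketone by chloride at the α-carbon C10 (C11 is neopentyl) followed by dehydration of the β-hydroxy ketone is the classical route to 2-chloroenones; no electrophilic chlorine is present, so the Z alkene survives, and ionisation of the C12–O bond is disfavoured because the allylic cation formed would be conjugated to the C9 carbonyl and so destabilised.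

Step 9
Reactants: 16 hex-5-ynoic acid; 17 formaldehyde (as paraformaldehyde)
Product: 19 7-hydroxyhept-5-ynoic acid, via dilithium salt 18 (not isolated)
Conditions: n-BuLi (2.2 equiv), THF, −78 °C → 0 °C; (CH2O)n, 0 °C → rt; aq. HCl
Reagents that add atoms: none
Why: Hydroxymethylation of a lithium acetylide, in which two equivalents of base give the carboxylate/acetylide dianion and only its carbon terminus adds to formaldehyde (C7).

Step 10
Reactants: 19 7-hydroxyhept-5-ynoic acid
Product: 20 methyl 7-hydroxyhept-5-ynoate
Conditions: MeOH, H2SO4 (cat.), rt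
Reagents that add atoms: methanol, CO
Why: Fischer esterification in excess methanol, which does not affect the propargylic alcohol.

Step 11
Reactants: 20 methyl 7-hydroxyhept-5-ynoate
Product: 21 methyl (Z)-7-hydroxyhept-5-enoate
Conditions: H2 (1 atm), Pd/CaCO3 poisoned with Pb(OAc)2 (Lindlar catalyst), quinoline, EtOAc, rt
Reagents that add atoms: none
Why: Lindlar semihydrogenation delivers H2 syn to the alkyne and stops at the Z alkene, which sets 5Z.

Step 12
Reactants: 21 methyl (Z)-7-hydroxyhept-5-enoate
Product: 22 methyl (Z)-7-oxohept-5-enoate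
Conditions: Dess–Martin periodinane, pyridine, CH2Cl2, 0 °C
Reagents that add atoms: none
Why: Dess–Martin oxidation of the allylic alcohol under buffered, non-equilibrating conditions should preserve the Z geometry; the enal is used immediately.

Step 13
Reactants: 15 (S)-2-chloro-4-[(Z)-oct-2-en-1-yl]-4-(triethylsilyloxy)cyclopent-2-en-1-one; 22 methyl (Z)-7-oxohept-5-enoate
Product: 24 methyl (5Z)-7-[(2S)-4-chloro-2-[(Z)-oct-2-en-1-yl]-5-oxo-2-(triethylsilyloxy)cyclopent-3-en-1-yl]-7-hydroxyhept-5-enoate (diastereomers at C7 and C8), via lithium dienolate 23 (not isolated)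
Conditions: LiN(i-Pr)2 (1.1 equiv), THF, −78 °C; then 22, −78 °C; AcOH quench at −78 °C
Reagents that add atoms: none
Why: Directed aldol addition, in which C8 is the only enolisable position of 15 and its lithium enolate adds 1,2 to the enal; β-loss of the C12 silyloxy group is held back because it would give an antiaromatic cyclopentadienone, and the C7/C8 diastereomers are carried on together because both centres vanish in step 14.

Step 14
Reactants: 24 methyl (5Z)-7-[(2S)-4-chloro-2-[(Z)-oct-2-en-1-yl]-5-oxo-2-(triethylsilyloxy)cyclopent-3-en-1-yl]-7-hydroxyhept-5-enoate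
Product: 26 methyl (5Z,7E)-7-[(2R)-4-chloro-2-[(Z)-oct-2-en-1-yl]-5-oxo-2-(triethylsilyloxy)cyclopent-3-en-1-ylidene]hept-5-enoate, via mesylate 25 (not isolated)
Conditions: MsCl, Et3N, CH2Cl2, −20 °C → rt
Reagents that add atoms: none
Why: Mesylation of the secondary aldol hydroxyl and E1cB elimination by triethylamine should favour the more stable 7E alkylidene, with C6 turned away from the C9 carbonyl; the 5Z alkene is not touched and any 7Z isomer is separable.

Step 15
Reactants: 26 methyl (5Z,7E)-7-[(2R)-4-chloro-2-[(Z)-oct-2-en-1-yl]-5-oxo-2-(triethylsilyloxy)cyclopent-3-en-1-ylidene]hept-5-enoate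
Product: 27 methyl (5Z,7E)-7-[(2R)-4-chloro-2-hydroxy-2-[(Z)-oct-2-en-1-yl]-5-oxocyclopent-3-en-1-ylidene]hept-5-enoate
Conditions: HF·pyridine, THF, 0 °C → rt
Reagents that add atoms: none
Why: Fluoride-driven Si–O cleavage under mildly acidic conditions, which the base-sensitive cross-conjugated dienone tolerates better than basic fluoride sources.

Step 16
Reactants: 27 methyl (5Z,7E)-7-[(2R)-4-chloro-2-hydroxy-2-[(Z)-oct-2-en-1-yl]-5-oxocyclopent-3-en-1-ylidene]hept-5-enoate
Product: 28 methyl (5Z,7E)-7-[(2R)-2-acetoxy-4-chloro-2-[(Z)-oct-2-en-1-yl]-5-oxocyclopent-3-en-1-ylidene]hept-5-enoate (CNP0248978.4)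
Conditions: Ac2O, DMAP, Et3N, CH2Cl2, rt
Reagents that add atoms: acetic anhydride, CC(=O)OC(C)=O
Why: DMAP-catalysed acylation of the tertiary alcohol proceeds with retention at C12, and because C8 carries no hydrogen neither β-elimination nor retro-aldol cleavage can compete.

**Compound list**

1 | ethyl 3-(trimethylsilyl)propiolate | CCOC(=O)C#C[Si](C)(C)C | starting material
2 | allylmagnesium bromide | C=CC[Mg]Br | starting material
3 | 1-(trimethylsilyl)hex-5-en-1-yn-3-one (formed and consumed in step 1) | C=CCC(=O)C#C[Si](C)(C)C | intermediate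
4 | 4-[(trimethylsilyl)ethynyl]hepta-1,6-dien-4-ol | C=CCC(O)(CC=C)C#C[Si](C)(C)C | intermediate
5 | 4-ethynylhepta-1,6-dien-4-ol | C=CCC(O)(CC=C)C#C | intermediate
6 | triethyl[(4-ethynylhepta-1,6-dien-4-yl)oxy]silane | C=CCC(CC=C)(O[Si](CC)(CC)CC)C#C | intermediate
7 | 3,3'-[2-ethynyl-2-(triethylsilyloxy)propane-1,3-diyl]bis(1,2,4-trioxolane), stereoisomer mixture (formed and consumed in step 4) | C#CC(CC1OCOO1)(CC1OCOO1)O[Si](CC)(CC)CC | intermediate
8 | 3-ethynyl-3-(triethylsilyloxy)pentanedial (achiral, C12 prochiral) | O=CCC(CC=O)(O[Si](CC)(CC)CC)C#C | intermediate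
9 | (S)-4-(2-oxoethyl)-4-(triethylsilyloxy)cyclopent-2-en-1-one (C12 arranged as in the target; the descriptor is S because C8 still ranks below C11) | O=CC[C@@]1(O[Si](CC)(CC)CC)C=CC(=O)C1 | intermediate
10 | hexyltriphenylphosphonium bromide | CCCCCC[P+](c1ccccc1)(c1ccccc1)c1ccccc1.[Br-] | starting material
11 | hexylidenetriphenylphosphorane (formed and consumed in step 6) | CCCCCC=P(c1ccccc1)(c1ccccc1)c1ccccc1 | intermediate
12 | (S)-4-[(Z)-oct-2-en-1-yl]-4-(triethylsilyloxy)cyclopent-2-en-1-one | CCCCC/C=C\C[C@@]1(O[Si](CC)(CC)CC)C=CC(=O)C1 | intermediate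
13 | (4S)-4-[(Z)-oct-2-en-1-yl]-4-(triethylsilyloxy)-6-oxabicyclo[3.1.0]hexan-2-one, both epoxide faces (C1 and C5 not defined) | CCCCC/C=C\C[C@@]1(O[Si](CC)(CC)CC)C2OC2C(=O)C1 | intermediate
14 | (4S)-2-chloro-3-hydroxy-4-[(Z)-oct-2-en-1-yl]-4-(triethylsilyloxy)cyclopentan-1-one, C2 and C3 not defined (formed and consumed in step 8) | CCCCC/C=C\C[C@@]1(O[Si](CC)(CC)CC)C(O)C(Cl)C(=O)C1 | intermediate
15 | (S)-2-chloro-4-[(Z)-oct-2-en-1-yl]-4-(triethylsilyloxy)cyclopent-2-en-1-one | CCCCC/C=C\C[C@@]1(O[Si](CC)(CC)CC)C=C(Cl)C(=O)C1 | intermediate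
16 | hex-5-ynoic acid | C#CCCCC(=O)O | starting material
17 | formaldehyde (used as paraformaldehyde) | C=O | starting material
18 | lithium 6-lithiohex-5-ynoate (formed and consumed in step 9) | [Li]C#CCCCC(=O)O[Li] | intermediate
19 | 7-hydroxyhept-5-ynoic acid | OCC#CCCCC(=O)O | intermediate
20 | methyl 7-hydroxyhept-5-ynoate | COC(=O)CCCC#CCO | intermediate
21 | methyl (Z)-7-hydroxyhept-5-enoate | COC(=O)CCC/C=C\CO | intermediate
22 | methyl (Z)-7-oxohept-5-enoate | COC(=O)CCC/C=C\C=O | intermediate
23 | lithium (3S)-5-chloro-3-[(Z)-oct-2-en-1-yl]-3-(triethylsilyloxy)cyclopenta-1,4-dien-1-olate (formed and consumed in step 13) | CCCCC/C=C\C[C@@]1(O[Si](CC)(CC)CC)C=C(Cl)C(O[Li])=C1 | intermediate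
24 | methyl (5Z)-7-[(2S)-4-chloro-2-[(Z)-oct-2-en-1-yl]-5-oxo-2-(triethylsilyloxy)cyclopent-3-en-1-yl]-7-hydroxyhept-5-enoate, diastereomers at C7 and C8 | CCCCC/C=C\C[C@@]1(O[Si](CC)(CC)CC)C=C(Cl)C(=O)C1C(O)/C=C\CCCC(=O)OC | intermediate
25 | methyl (5Z)-7-[(2S)-4-chloro-2-[(Z)-oct-2-en-1-yl]-5-oxo-2-(triethylsilyloxy)cyclopent-3-en-1-yl]-7-(methanesulfonyloxy)hept-5-enoate (formed and consumed in step 14) | CCCCC/C=C\C[C@@]1(O[Si](CC)(CC)CC)C=C(Cl)C(=O)C1C(OS(C)(=O)=O)/C=C\CCCC(=O)OC | intermediate
26 | methyl (5Z,7E)-7-[(2R)-4-chloro-2-[(Z)-oct-2-en-1-yl]-5-oxo-2-(triethylsilyloxy)cyclopent-3-en-1-ylidene]hept-5-enoate | CCCCC/C=C\C[C@@]1(O[Si](CC)(CC)CC)C=C(Cl)C(=O)/C1=C/C=C\CCCC(=O)OC | intermediate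
27 | methyl (5Z,7E)-7-[(2R)-4-chloro-2-hydroxy-2-[(Z)-oct-2-en-1-yl]-5-oxocyclopent-3-en-1-ylidene]hept-5-enoate | CCCCC/C=C\C[C@@]1(O)C=C(Cl)C(=O)/C1=C/C=C\CCCC(=O)OC | intermediate
28 | methyl (5Z,7E)-7-[(2R)-2-acetoxy-4-chloro-2-[(Z)-oct-2-en-1-yl]-5-oxocyclopent-3-en-1-ylidene]hept-5-enoate (CNP0248978.4; 12R,5Z,7E,14Z) | CCCCC/C=C\C[C@@]1(OC(C)=O)C=C(Cl)C(=O)/C1=C/C=C\CCCC(=O)OC | target

**Totals**

Total step count: 16. Longest linear sequence: 12 steps (steps 1–8 and 13–16, from 1); the enal 22 is made in a 4-step side branch (steps 9–12).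

**Steps most likely to fail**

Step 5 (Proposed new method). The catalyst may fail to tell the two formyl arms apart, the terminal alkyne may divert the rhodium (vinylidene formation, oligomerisation), or the acyl rhodium hydride may decarbonylate before ring closure. The fallback uses known chemistry and takes the stereocentre from the chiral pool. It sets out from 2, which is added in THF at −78 °C to purchased (R)-4-(tert-butyldimethylsilyloxy)cyclopent-2-en-1-one F1. 1,2-Addition anti to the silyloxy group should give (1S,4R)-1-allyl-4-(tert-butyldimethylsilyloxy)cyclopent-2-en-1-ol F2. Bu4NF then frees (1S,4R)-1-allylcyclopent-2-ene-1,4-diol F3, and MnO2 oxidises only the secondary allylic alcohol to (S)-4-allyl-4-hydroxycyclopent-2-en-1-one F4, so the original stereocentre is spent after it has set the quaternary one. Et3SiOTf/2,6-lutidine gives (S)-4-allyl-4-(triethylsilyloxy)cyclopent-2-en-1-one F5. Ozonolysis of its terminal alkene (dye end point, PPh3; the electron-poor ring alkene reacts more slowly) comes back to the route at 9.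

Step 6. The strongly basic ylide may remove a proton at C8 or C13, with β-loss of the silyloxy group, or add to the enone carbonyl, and the Z selectivity may erode. The fallback builds the alkene and the chain in two separate bond formations. It sets out from 9: Stork–Zhao iodo-olefination with the less basic ylide from (iodomethyl)triphenylphosphonium iodide and NaN(SiMe3)2 (THF/DMPU, −78 °C) should give (S)-4-[(Z)-3-iodoprop-2-en-1-yl]-4-(triethylsilyloxy)cyclopent-2-en-1-one F6. Negishi coupling of F6 with pentylzinc bromide and Pd(PPh3)4 (zerovalent palladium, THF, rt) retains the alkene geometry, tolerates the enone and comes back to the route at 12.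

Step 8. The triethylsilyl ether may be cleaved by the aqueous acid before the epoxide has opened, or the sequence may stall at the chlorohydrin. The fallback runs the chlorination on the unprotected carbinol. It sets out from 12: HF·pyridine gives (S)-4-hydroxy-4-[(Z)-oct-2-en-1-yl]cyclopent-2-en-1-one F7. H2O2/NaOH in MeOH at −20 °C gives (4S)-4-hydroxy-4-[(Z)-oct-2-en-1-yl]-6-oxabicyclo[3.1.0]hexan-2-one F8. Concentrated HCl in acetone, now free to be used as long as the dehydration needs, gives (S)-2-chloro-4-hydroxy-4-[(Z)-oct-2-en-1-yl]cyclopent-2-en-1-one F9. Et3SiOTf/2,6-lutidine comes back to the route at 15.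

Further compounds
F1 | step 5 | (R)-4-(tert-butyldimethylsilyloxy)cyclopent-2-en-1-one (purchased) | O=C1C=C[C@H](O[Si](C)(C)C(C)(C)C)C1
F2 | step 5 | (1S,4R)-1-allyl-4-(tert-butyldimethylsilyloxy)cyclopent-2-en-1-ol | C=CC[C@@]1(O)C=C[C@H](O[Si](C)(C)C(C)(C)C)C1
F3 | step 5 | (1S,4R)-1-allylcyclopent-2-ene-1,4-diol | C=CC[C@@]1(O)C=C[C@H](O)C1
F4 | step 5 | (S)-4-allyl-4-hydroxycyclopent-2-en-1-one | C=CC[C@@]1(O)C=CC(=O)C1
F5 | step 5 | (S)-4-allyl-4-(triethylsilyloxy)cyclopent-2-en-1-one | C=CC[C@@]1(O[Si](CC)(CC)CC)C=CC(=O)C1
F6 | step 6 | (S)-4-[(Z)-3-iodoprop-2-en-1-yl]-4-(triethylsilyloxy)cyclopent-2-en-1-one | I/C=C\C[C@@]1(O[Si](CC)(CC)CC)C=CC(=O)C1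
F7 | step 8 | (S)-4-hydroxy-4-[(Z)-oct-2-en-1-yl]cyclopent-2-en-1-one | CCCCC/C=C\C[C@@]1(O)C=CC(=O)C1
F8 | step 8 | (4S)-4-hydroxy-4-[(Z)-oct-2-en-1-yl]-6-oxabicyclo[3.1.0]hexan-2-one, both epoxide faces | CCCCC/C=C\C[C@@]1(O)C2OC2C(=O)C1
F9 | step 8 | (S)-2-chloro-4-hydroxy-4-[(Z)-oct-2-en-1-yl]cyclopent-2-en-1-one | CCCCC/C=C\C[C@@]1(O)C=C(Cl)C(=O)C1
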